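## Retrosynthetic overview

1. Kanzonol V (14) ⇒ 2‑hydroxystilbene 12: the furan C2–O bond is made last by dehydrogenative quinone‑methide cyclisation, the way 2‑arylbenzofurans are thought to arise in the plant.
2. 12 ⇒ Wittig union of the A‑ring phosphonium salt 5 with the B‑ring chromene aldehyde 10.
3. 10 ⇒ o‑prenylphenol 8: the pyran ring is closed by DDQ through an o‑quinone methide and oxa‑6π electrocyclisation; the 4‑O‑silyl group forces closure onto O‑2.
4. 5 and 8 ⇒ 2,4‑dihydroxybenzaldehyde (1) by regiodivergent C‑prenylation (C5 under acid, C3 under base).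
5. Ring order: pyran ring first (step 5), furan ring last (step 7); both benzene rings are bought.

Assumption: kanzonol V has no stereocentre, so "single enantiomer" needs no stereocontrol; the stilbene C=C geometry of 11/12 is the only stereo‑element on the way and is erased in step 7.

## Route

Step 1
Reactants: 1 2,4-dihydroxybenzaldehyde; 2 2-methylbut-3-en-2-ol
Product: 3 2,4-dihydroxy-5-(3-methylbut-2-en-1-yl)benzaldehyde
Conditions: BF3·OEt2 (0.5 equiv), dioxane, rt, 16 h
Reagents that add atoms: none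
Why: Friedel–Crafts prenylation in which BF3 ionises the tertiary allylic alcohol to the dimethylallyl cation, which attacks C5 (para to the 2‑OH, ortho to the 4‑OH, least hindered); the minor 3‑isomer is removed by chromatography and no stereocentre is formed.

Step 2
Reactants: 3 2,4-dihydroxy-5-(3-methylbut-2-en-1-yl)benzaldehyde
Product: 5 [2,4-dihydroxy-5-(3-methylbut-2-en-1-yl)benzyl]triphenylphosphonium bromide, via benzylic alcohol 4 (not isolated)
Conditions: NaBH4, THF–MeOH, 0 °C; then PPh3·HBr, MeCN, rt (one pot)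
Reagents that add atoms: triphenylphosphine hydrobromide, [Br-].c1ccc(cc1)[PH+](c1ccccc1)c1ccccc1
Why: Borohydride reduction gives the labile o,p‑dihydroxybenzyl alcohol, which ionises under the mildly acidic PPh3·HBr and is trapped by PPh3 (SN1 phosphonium salt formation) before it can polymerise.

Step 3
Reactants: 1 2,4-dihydroxybenzaldehyde; 6 1-bromo-3-methylbut-2-ene (prenyl bromide)
Product: 7 2,4-dihydroxy-3-(3-methylbut-2-en-1-yl)benzaldehyde
Conditions: KOH (2.2 equiv), H2O, 0 °C → rt; then dilute HCl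
Reagents that add atoms: none
Why: C‑alkylation of the ambident resorcinol dianion in water, where solvation of oxygen suppresses O‑alkylation and the carbon flanked by both oxygens (C3) is the most nucleophilic site; the minor 5‑isomer and the O‑prenyl ether are separated.

Step 4
Reactants: 7 2,4-dihydroxy-3-(3-methylbut-2-en-1-yl)benzaldehyde
Product: 8 4-[(tert-butyldimethylsilyl)oxy]-2-hydroxy-3-(3-methylbut-2-en-1-yl)benzaldehyde
Conditions: TBSCl (1.05 equiv), imidazole, CH2Cl2, 0 °C
Reagents that add atoms: tert-butyldimethylsilyl chloride, CC(C)(C)[Si](C)(C)Cl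
Why: Regioselective silylation, because the 2‑OH is hydrogen‑bonded to the aldehyde and doubly flanked, so only the more acidic 4‑OH reacts.

Step 5
Reactants: 8 4-[(tert-butyldimethylsilyl)oxy]-2-hydroxy-3-(3-methylbut-2-en-1-yl)benzaldehyde
Product: 10 5-[(tert-butyldimethylsilyl)oxy]-2,2-dimethyl-2H-chromene-8-carbaldehyde, via ortho-quinone methide 9 (not isolated)
Conditions: DDQ (1.2 equiv), toluene, 80 °C, 3 h
Reagents that add atoms: none
Why: DDQ dehydrogenative cyclisation of an o‑prenylphenol, in which hydride abstraction from the benzylic‑allylic CH2 and loss of the phenol proton give o‑quinone methide 9, which closes by oxa‑6π electrocyclisation; with O‑4 silylated only O‑2 can close, which fixes the pyran regiochemistry.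

Step 6
Reactants: 5 [2,4-dihydroxy-5-(3-methylbut-2-en-1-yl)benzyl]triphenylphosphonium bromide; 10 5-[(tert-butyldimethylsilyl)oxy]-2,2-dimethyl-2H-chromene-8-carbaldehyde
Product: 12 (E)-4-[2-(5-hydroxy-2,2-dimethyl-2H-chromen-8-yl)ethenyl]-6-(3-methylbut-2-en-1-yl)benzene-1,3-diol, via silyl ether stilbene 11 (not isolated)
Conditions: 5 (1.2 equiv), LiHMDS (3.6 equiv), THF, −78 → 0 °C; 10, 0 °C → rt; then TBAF (1.5 equiv), rt; aq NH4Cl; product kept under Ar and used at once
Reagents that add atoms: none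
Why: Wittig olefination of the bis‑phenoxide ylide (three equivalents of base per salt: two ArOH and the CH2P+) with the non‑enolisable aldehyde, followed by fluoride desilylation in the same flask; an E‑rich E/Z mixture is expected and is acceptable because both isomers converge in step 7.

Step 7
Reactants: 12 (E)-4-[2-(5-hydroxy-2,2-dimethyl-2H-chromen-8-yl)ethenyl]-6-(3-methylbut-2-en-1-yl)benzene-1,3-diol
Product: 14 kanzonol V, via stilbenequinone 13 (not isolated)
Conditions: DDQ (1.0 equiv, added dropwise), THF, 0 °C, 20 min, Ar; aq NaHCO3/ascorbate quench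
Reagents that add atoms: none
Why: Proposed new method: DDQ dehydrogenates the unprotected 4,4′‑dihydroxystilbene to the extended quinone methide 13, the A‑ring 2‑OH (the only free ortho‑hydroxyl, since the B‑ring ortho oxygen is the pyran ether) adds 5‑exo to the exocyclic carbon next to ring B and tautomerisation gives the aromatic benzofuran, while 1.0 equiv at 0 °C leaves no oxidant for the much slower hydride abstraction at the prenyl CH2 next to the 6‑OH; the closest known reactions are the DDQ oxidative cyclisation of 2‑hydroxystilbenes to 2‑arylbenzofurans and the oxidation of 4,4′‑dihydroxystilbenes to stilbenequinones.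

## Compound list

1 | 2,4-dihydroxybenzaldehyde | O=Cc1ccc(O)cc1O | starting material
2 | 2-methylbut-3-en-2-ol | C=CC(C)(C)O | starting material
3 | 2,4-dihydroxy-5-(3-methylbut-2-en-1-yl)benzaldehyde | CC(C)=CCc1cc(C=O)c(O)cc1O | intermediate
4 | 4-(hydroxymethyl)-6-(3-methylbut-2-en-1-yl)benzene-1,3-diol | CC(C)=CCc1cc(CO)c(O)cc1O | intermediate
5 | [2,4-dihydroxy-5-(3-methylbut-2-en-1-yl)benzyl]triphenylphosphonium bromide | CC(C)=CCc1cc(C[P+](c2ccccc2)(c2ccccc2)c2ccccc2)c(O)cc1O.[Br-] | intermediate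
6 | 1-bromo-3-methylbut-2-ene (prenyl bromide) | CC(C)=CCBr | starting material
7 | 2,4-dihydroxy-3-(3-methylbut-2-en-1-yl)benzaldehyde | CC(C)=CCc1c(O)ccc(C=O)c1O | intermediate
8 | 4-[(tert-butyldimethylsilyl)oxy]-2-hydroxy-3-(3-methylbut-2-en-1-yl)benzaldehyde | CC(C)=CCc1c(O[Si](C)(C)C(C)(C)C)ccc(C=O)c1O | intermediate
9 | 4-[(tert-butyldimethylsilyl)oxy]-5-(3-methylbut-2-en-1-ylidene)-6-oxocyclohexa-1,3-diene-1-carbaldehyde (ortho-quinone methide, exocyclic geometry undefined) | CC(C)=CC=C1C(=O)C(C=O)=CC=C1O[Si](C)(C)C(C)(C)C | intermediate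
10 | 5-[(tert-butyldimethylsilyl)oxy]-2,2-dimethyl-2H-chromene-8-carbaldehyde | CC1(C)C=Cc2c(O[Si](C)(C)C(C)(C)C)ccc(C=O)c2O1 | intermediate
11 | (E)-4-(2-{5-[(tert-butyldimethylsilyl)oxy]-2,2-dimethyl-2H-chromen-8-yl}ethenyl)-6-(3-methylbut-2-en-1-yl)benzene-1,3-diol | CC(C)=CCc1cc(/C=C/c2ccc(O[Si](C)(C)C(C)(C)C)c3C=CC(C)(C)Oc23)c(O)cc1O | intermediate
12 | (E)-4-[2-(5-hydroxy-2,2-dimethyl-2H-chromen-8-yl)ethenyl]-6-(3-methylbut-2-en-1-yl)benzene-1,3-diol (E drawn, E-rich mixture) | CC(C)=CCc1cc(/C=C/c2ccc(O)c3C=CC(C)(C)Oc23)c(O)cc1O | intermediate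
13 | 8-{2-[2-hydroxy-5-(3-methylbut-2-en-1-yl)-4-oxocyclohexa-2,5-dien-1-ylidene]ethylidene}-2,2-dimethyl-2H-chromen-5(8H)-one (stilbenequinone, exocyclic geometry undefined) | CC(C)=CCC1=CC(=CC=C2C=CC(=O)C3=C2OC(C)(C)C=C3)C(O)=CC1=O | intermediate
14 | kanzonol V, 2-(5-hydroxy-2,2-dimethyl-2H-chromen-8-yl)-5-(3-methylbut-2-en-1-yl)-1-benzofuran-6-ol | CC(C)=CCc1cc2cc(-c3ccc(O)c4c3OC(C)(C)C=C4)oc2cc1O | target

## Step count

Total steps: 7. Longest linear sequence: 5 (steps 3, 4, 5, 6, 7).

## Steps most likely to fail, with fallbacks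

Step 7 (chemoselective oxidative furan closure on an unprotected prenylated polyphenol; risk of over‑oxidation of the 6‑OH/5‑prenyl pair to a second chromene, or of intermolecular coupling). The fallback sets out from 3 and 10 and comes back at 14. The 4‑OH of 3 is silylated (TBSCl, imidazole) to 4-[(tert-butyldimethylsilyl)oxy]-2-hydroxy-5-(3-methylbut-2-en-1-yl)benzaldehyde F1, which is converted as in step 2 into {4-[(tert-butyldimethylsilyl)oxy]-2-hydroxy-5-(3-methylbut-2-en-1-yl)benzyl}triphenylphosphonium bromide F2. Wittig reaction of F2 (2.2 equiv LiHMDS, no fluoride) with 10 gives 5-[(tert-butyldimethylsilyl)oxy]-2-[(E)-2-{5-[(tert-butyldimethylsilyl)oxy]-2,2-dimethyl-2H-chromen-8-yl}ethenyl]-4-(3-methylbut-2-en-1-yl)phenol F3, in which the stilbene 2‑OH is the only free hydroxyl and the prenyl group has no free ortho‑OH. Hypervalent‑iodine oxidative cyclisation (PhI(OAc)2, MeCN, rt) then gives 6-O,5′-O-bis(tert-butyldimethylsilyl)kanzonol V F4, and TBAF releases 14.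

Step 6 (Wittig reaction of a p‑oxidobenzyl ylide, which can expel PPh3 to a quinone methide instead of olefinating). The fallback sets out from 10 and comes back at 11, which is desilylated to 12 with TBAF as in step 6. Methylenation of 10 (Ph3P=CH2, THF, 0 °C) gives tert-butyl[(8-ethenyl-2,2-dimethyl-2H-chromen-5-yl)oxy]dimethylsilane F5. Commercial 4‑bromoresorcinol is prenylated with 2 under the step 1 conditions to 4-bromo-6-(3-methylbut-2-en-1-yl)benzene-1,3-diol F6. Heck coupling of F5 with F6 (Pd(OAc)2, P(o‑tol)3, Et3N, DMF, 100 °C) gives 11 as the E isomer.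

Step 5 (DDQ closure onto a hydrogen‑bonded hydroxyl of an electron‑poor ring may be slow or lose the silyl group). The fallback sets out from 8 and comes back at 10. Selenoetherification of 8 (PhSeCl, pyridine, CH2Cl2, −78 °C; 6‑endo attack of O‑2 on the tertiary carbon) gives racemic 5-[(tert-butyldimethylsilyl)oxy]-2,2-dimethyl-3-(phenylselanyl)-3,4-dihydro-2H-chromene-8-carbaldehyde F7. Oxidation to the selenoxide (mCPBA, −78 °C, then i‑Pr2NEt, rt) and syn‑elimination toward C4 give 10.

## Further compounds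

F1 | step 7 | 4-[(tert-butyldimethylsilyl)oxy]-2-hydroxy-5-(3-methylbut-2-en-1-yl)benzaldehyde | CC(C)=CCc1cc(C=O)c(O)cc1O[Si](C)(C)C(C)(C)C
F2 | step 7 | {4-[(tert-butyldimethylsilyl)oxy]-2-hydroxy-5-(3-methylbut-2-en-1-yl)benzyl}triphenylphosphonium bromide | CC(C)=CCc1cc(C[P+](c2ccccc2)(c2ccccc2)c2ccccc2)c(O)cc1O[Si](C)(C)C(C)(C)C.[Br-]
F3 | step 7 | 5-[(tert-butyldimethylsilyl)oxy]-2-[(E)-2-{5-[(tert-butyldimethylsilyl)oxy]-2,2-dimethyl-2H-chromen-8-yl}ethenyl]-4-(3-methylbut-2-en-1-yl)phenol | CC(C)=CCc1cc(/C=C/c2ccc(O[Si](C)(C)C(C)(C)C)c3C=CC(C)(C)Oc23)c(O)cc1O[Si](C)(C)C(C)(C)C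
F4 | step 7 | 6-O,5′-O-bis(tert-butyldimethylsilyl)kanzonol V | CC(C)=CCc1cc2cc(-c3ccc(O[Si](C)(C)C(C)(C)C)c4C=CC(C)(C)Oc34)oc2cc1O[Si](C)(C)C(C)(C)C
F5 | step 6 | tert-butyl[(8-ethenyl-2,2-dimethyl-2H-chromen-5-yl)oxy]dimethylsilane | C=Cc1ccc(O[Si](C)(C)C(C)(C)C)c2C=CC(C)(C)Oc12
F6 | step 6 | 4-bromo-6-(3-methylbut-2-en-1-yl)benzene-1,3-diol | CC(C)=CCc1cc(Br)c(O)cc1O
F7 | step 5 | 5-[(tert-butyldimethylsilyl)oxy]-2,2-dimethyl-3-(phenylselanyl)-3,4-dihydro-2H-chromene-8-carbaldehyde (racemic) | CC1(C)Oc2c(C=O)ccc(O[Si](C)(C)C(C)(C)C)c2CC1[Se]c1ccccc1
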